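All runs were computed on assumed constants, noise included.

4 questions stand on 4 flasks that differ in their electrophile charge, and two earlier runs, read up to 15.0 min, stand beside them.

| flask | electrophile | nucleophile | free base | remark | time |
|---|---|---|---|---|---|
| north | 0.18 M | 0.13 M (in portions, 2) | 0.18 M | run made earlier; portions every 8.0 min |  |
| south-east | 0.18 M | 0.095 M (in portions, 2) | 0.18 M | run made earlier; portions every 8.0 min |  |
| Monday's | 0.060 M | 0.189 M (in portions, 2) | 0.180 M | the portions of nucleophile follow each other after 8.0 min, the first at the start | 80 min |
| Saturday's | 0.050 M | 0.189 M (in portions, 2) | 0.180 M | the portions of nucleophile follow each other after 8.0 min, the first at the start | 80 min |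
| Tuesday's | 0.40 M | 0.189 M (in portions, 2) | 0.180 M | the portions of nucleophile follow each other after 8.0 min, the first at the start | 80 min |
| Sunday's | 0.18 M | 0.189 M (in portions, 2) | 0.180 M | the portions of nucleophile follow each other after 8.0 min, the first at the start | 80 min |

| run | time / min | target / % |
|---|---|---|
| north | 1.33 | 14.2 |
| north | 2.50 | 19.2 |
| north | 5.00 | 21.0 |
| north | 8.00 | 25.7 |
| north | 15.0 | 44.7 |
| south-east | 3.00 | 16.1 |
| south-east | 6.00 | 19.1 |
| south-east | 10.0 | 29.8 |
| south-east | 12.0 | 32.7 |
| south-east | 15.0 | 36.4 |

(each reading ± 1 percentage point)

- ranking by amount of target, in percent of the electrophile charged, from high to low, at 80 min (Monday's / Saturday's / Tuesday's / Sunday's)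
- the same order at 5.0 h (Monday's / Saturday's / Tuesday's / Sunday's)
- the amount of target, in percent of the electrophile charged of the flask you put first, at 80 min
- the amount of target, in percent of the electrophile charged of the flask you put last, at 80 min

- the numbers in the tables scatter with a standard deviation of 1 percentage point

Assuming that each target uses one nucleophile, the first reckoning needs the charge ratio, the whole nucleophile charge as a fraction of the electrophile charge, which for Tuesday's is 47.2%. Below one, the nucleophile is the limiting reagent and the ratio is a ceiling on target as a fraction of the electrophile charged. The north run has a ceiling of 72.2% and reads 44.7% at 15.0 min, so the ceiling was not reached there and time has to be reckoned.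

After the second portion, the north run climbs from 25.7% to 44.7% in 7.00 min. That uses nucleophile at a pace of 0.0376 min⁻¹ of its own charge. At that pace the whole charge lasts 26.6 min, which is shorter than the 80 min asked, so this reckoning puts Tuesday's close under its ceiling and, with a ratio below one, last at 80 min.

Going round once more, the first answer is put back in for the other flasks. Their ratios are 3.15 for Monday's, 3.78 for Saturday's and 1.05 for Sunday's, so each nucleophile charge stands above the electrophile charge, and in Monday's and Saturday's this count leaves nucleophile beside the finished target. Both earlier runs have ratios below one, so their readings do not show what that surplus does.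

The forecast gives Saturday's > Monday's > Sunday's > Tuesday's at 80 min and Saturday's > Monday's > Sunday's > Tuesday's at 5.0 h, with 98% for the first flask and 45% for the last. For Monday's and Saturday's, it expects completion “with Saturday's slightly ahead”. On Tuesday's its number lies close to the ceiling reckoned here.

    electrophile + nucleophile → acid set free + target (k = 0.0675 L mol⁻¹ s⁻¹)
    nucleophile + acid set free ⇌ protonated nucleophile, settled at all times (K = 632 L mol⁻¹)
    acid set free + free base ⇌ salt of the base (K = 14.5 L mol⁻¹, k = 0.0601 L mol⁻¹ s⁻¹)
    nucleophile + target → over-reaction product (k = 0.00212 L mol⁻¹ s⁻¹)

The flasks give Sunday's > Monday's > Saturday's > Tuesday's at 80 min, with 78.3% for Sunday's and 43.9% for Tuesday's, and Sunday's > Tuesday's > Monday's > Saturday's at 5.0 h. At 80.0 min, over-reaction product holds 42.8% of the electrophile charged in Monday's, 51.5% in Saturday's and 2.61% in Sunday's. Tuesday's stands under its charge ratio of 47.2%. Its neighbour with 0.11 M of nucleophile has a charge ratio of 27.5% and gives 27.0% of target.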